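**Retrosynthetic overview**
- Last bond formed: C3′(sp2)–C4′(sp3), from the methyl-bearing alkene carbon to the first CH2 of the 6-phenylhexyl tail. This gives alkenyl iodide 13 (complete pyranone head, E geometry in place) and redox-active ester 15 of 7-phenylheptanoic acid, two electrophiles joined by Ni-electrocatalytic decarboxylative alkenylation.
- Enabling feature: the tail is a (CH2)6Ph chain with no heteroatom or stereocentre, so it can travel as a free primary radical from a carboxylic acid. The 2H-pyran-2-one ring is fully substituted (C3-OMe, C4-OMe, C5-Me, C6-CH2; no ring C–H or C–halogen), so it is a spectator to nickel and radicals. The E-C2′=C3′ geometry is stored in a C(sp2)–I bond.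
- 13 ⇐ O4-methylation of 4-hydroxypyranone 12 ⇐ lactonisation of 3,5-diketo ester 11 ⇐ aldol/oxidation joining the dianion of methyl 2-methoxy-3-oxopentanoate 4 with (E)-4-iodopent-3-enal 8.
- 8 ⇐ pent-3-yn-1-ol by syn-hydrozirconation/iodination (sets the E alkene once) and oxidation; 4 ⇐ crossed Claisen of methyl methoxyacetate with propanoyl chloride.
- Rings: the benzene ring is bought; the only ring formed is the 2-pyranone (step 6). No protecting groups.

Key step: step 9

Remark: the target has no stereocentre; its only stereo-element is the E trisubstituted alkene, so the route is built to deliver that single geometric isomer.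

**Route**

Step 1
Reactants: 1 methyl 2-methoxyacetate; 2 propanoyl chloride
Product: 4 methyl 2-methoxy-3-oxopentanoate (racemic), via lithium enolate 3 (not isolated)
Conditions: 1 (2.1 equiv), LiHMDS (2.1 equiv), THF, −78 °C; then 2 (1.0 equiv), −78 → −40 °C; 1 M HCl quench
Reagents that add atoms: none
Why: Crossed Claisen condensation: the chelated lithium enolate of the α-methoxy ester should be C-acylated by the acid chloride at −78 °C, and the spare equivalent of enolate deprotonates the more acidic β-keto ester as it forms so that it is not acylated twice; the C2 stereocentre forms racemic and is erased in step 6.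

Step 2
Reactants: 5 pent-3-yn-1-ol
Product: 7 (E)-4-iodopent-3-en-1-ol, via alkenylzirconocene alkoxide 6 (not isolated)
Conditions: Cp2Zr(H)Cl (2.6 equiv), THF, rt → 45 °C; then I2 (excess), 0 °C; aqueous work-up
Reagents that add atoms: iodine, II
Why: Hydrozirconation–iodination: after the first equivalent of Cp2Zr(H)Cl has converted the hydroxyl into its zirconium alkoxide, syn addition of Zr–H and equilibration by the excess hydride (reversible addition/β-hydride elimination) should place zirconium on the less hindered, methyl-bearing C4, and iodinolysis with retention then gives the E iodide (H and I cis, I trans to the C2 methylene), which fixes the alkene geometry of the target.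

Step 3
Reactants: 7 (E)-4-iodopent-3-en-1-ol
Product: 8 (E)-4-iodopent-3-enal
Conditions: Dess–Martin periodinane (1.2 equiv), NaHCO3, CH2Cl2, 0 °C; short silica plug, used at once
Reagents that add atoms: none
Why: Dess–Martin oxidation under bicarbonate buffer stops at the aldehyde and, being non-basic, should leave the β,γ-double bond out of conjugation with its E geometry untouched.

Step 4
Reactants: 4 methyl 2-methoxy-3-oxopentanoate; 8 (E)-4-iodopent-3-enal
Product: 10 methyl (7E)-5-hydroxy-8-iodo-2-methoxy-4-methyl-3-oxonon-7-enoate (mixture of diastereomers), via dilithium dienolate 9 (not isolated)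
Conditions: 4 (1.3 equiv), LDA (2.7 equiv), THF, −78 → 0 °C, then −78 °C; 8 (1.0 equiv), −78 °C; AcOH quench at −78 °C
Reagents that add atoms: none
Why: Aldol addition of a β-keto ester dianion: the γ-carbanion is the more reactive terminus of 9 and should add to the aldehyde carbonyl at −78 °C faster than it abstracts the α-protons of 8; the stereocentres at C2, C4 and C5 form as a mixture and need no control because steps 5 and 6 remove them all.

Step 5
Reactants: 10 methyl (7E)-5-hydroxy-8-iodo-2-methoxy-4-methyl-3-oxonon-7-enoate
Product: 11 methyl (7E)-8-iodo-2-methoxy-4-methyl-3,5-dioxonon-7-enoate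
Conditions: Dess–Martin periodinane (1.5 equiv), CH2Cl2, 0 °C → rt
Reagents that add atoms: none
Why: Dess–Martin oxidation of the β-hydroxy ketone to the 1,3-diketone under neutral conditions that the alkenyl iodide and the skipped alkene should tolerate; the C5 stereocentre disappears.

Step 6
Reactants: 11 methyl (7E)-8-iodo-2-methoxy-4-methyl-3,5-dioxonon-7-enoate
Product: 12 4-hydroxy-6-[(2E)-3-iodobut-2-en-1-yl]-3-methoxy-5-methyl-2H-pyran-2-one
Conditions: DBU (1.5 equiv), toluene, rt → 40 °C; 1 M HCl work-up
Reagents that add atoms: none
Why: Base-mediated lactonisation of a 3,5-diketo ester (6-exo-trig attack of the C5 enolate oxygen on the ester carbonyl, loss of methanol, tautomerisation), driven by formation of the acidic conjugated 4-hydroxy-2-pyranone; because 11 reacts as its 1,3-diketonate, the methylene between ketone and alkene should not be deprotonated and the alkene should stay in place, while the remaining sp3 stereocentres vanish.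

Step 7
Reactants: 12 4-hydroxy-6-[(2E)-3-iodobut-2-en-1-yl]-3-methoxy-5-methyl-2H-pyran-2-one
Product: 13 6-[(2E)-3-iodobut-2-en-1-yl]-3,4-dimethoxy-5-methyl-2H-pyran-2-one
Conditions: Me2SO4 (1.5 equiv), K2CO3 (2.0 equiv), acetone, rt
Reagents that add atoms: dimethyl sulfate, COS(=O)(=O)OC
Why: O-Alkylation of the pyranonate with a hard methylating agent under weak base (Williamson-type), conditions that favour methylation at the C4 oxygen to give the 2-pyranone and not the isomeric 4-pyranone; carbonate is too weak to deprotonate the C1′ methylene, so the skipped E alkene should be preserved.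

Step 8
Reactants: 14 7-phenylheptanoic acid
Product: 15 1,3-dioxoisoindolin-2-yl 7-phenylheptanoate
Conditions: N-hydroxyphthalimide (1.1 equiv), DIC (1.1 equiv), DMAP (10 mol%), CH2Cl2, rt
Reagents that add atoms: N-hydroxyphthalimide, O=C1c2ccccc2C(=O)N1O
Why: Steglich-type carbodiimide esterification with DMAP catalysis should give the N-acyloxyphthalimide (redox-active ester) as a bench-stable solid.

Step 9
Reactants: 13 6-[(2E)-3-iodobut-2-en-1-yl]-3,4-dimethoxy-5-methyl-2H-pyran-2-one; 15 1,3-dioxoisoindolin-2-yl 7-phenylheptanoate
Product: 17 lehualide E, 3,4-dimethoxy-5-methyl-6-[(2E)-3-methyl-9-phenylnon-2-en-1-yl]-2H-pyran-2-one, via 6-phenylhexyl radical 16 (not isolated)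
Conditions: 15 (2.0 equiv), NiCl2·6H2O (10 mol%), 2,2′-bipyridine (10 mol%), AgNO3 (30 mol%, plated in situ as Ag nanoparticles on the cathode), LiCl, DMF, Mg anode / RVC cathode, undivided cell, constant current (ca. 3 F/mol), rt
Reagents that add atoms: none
Why: Cathodically generated low-valent (bpy)Ni inserts into the C(sp2)–I bond of 13 with retention, while single-electron reduction of 15 (at the Ag-coated cathode or by Ni(I)) cleaves the N–O bond and expels CO2 to give primary radical 16; capture of 16 by the alkenyl–Ni(II) species gives an alkenyl(alkyl)Ni(III) complex that reductively eliminates the new C(sp2)–C(sp3) bond, with the Mg anode supplying the electrons. The closest known reaction type is the Ni-electrocatalytic decarboxylative alkenylation of redox-active esters with alkenyl iodides, a cross-electrophile coupling used to assemble E-trisubstituted polyene chains. No ring is closed and no stereocentre is created. The E geometry is transferred, not made: oxidative addition and reductive elimination at nickel are stereoretentive and the alkenyl–nickel intermediate should be configurationally stable at room temperature. The step needs cross- over homo-coupling and chemoselectivity towards the pyranone; these should be secured by the unhindered primary radical used in excess, by the fully substituted 2H-pyran-2-one ring (C3-OMe, C4-OMe, C5-Me, C6-CH2: no ring C–H or C–X for nickel or radicals to engage, and a reduction potential expected to lie beyond that of 15), and by phthalimide anion being the only base formed, too weak to deprotonate the doubly activated C1′ methylene.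

**Compound list**
1 | methyl 2-methoxyacetate | COCC(=O)OC | starting material
2 | propanoyl chloride | CCC(=O)Cl | starting material
3 | lithium enolate of methyl 2-methoxyacetate (lithium 1,2-dimethoxyethen-1-olate) | [Li]OC(OC)=COC | intermediate
4 | methyl 2-methoxy-3-oxopentanoate (racemic) | CCC(=O)C(OC)C(=O)OC | intermediate
5 | pent-3-yn-1-ol | CC#CCCO | starting material
6 | chlorozirconocene alkoxide of (E)-4-(chlorozirconocenyl)pent-3-en-1-ol (Cp rings drawn σ-bonded) | Cl[Zr](OCC/C=C(\C)[Zr](Cl)(C1C=CC=C1)C1C=CC=C1)(C1C=CC=C1)C1C=CC=C1 | intermediate
7 | (E)-4-iodopent-3-en-1-ol | OCC/C=C(\C)I | intermediate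
8 | (E)-4-iodopent-3-enal | O=CC/C=C(\C)I | intermediate
9 | dilithium dienolate (dianion) of methyl 2-methoxy-3-oxopentanoate | CC=C(O[Li])C(OC)=C(OC)O[Li] | intermediate
10 | methyl (7E)-5-hydroxy-8-iodo-2-methoxy-4-methyl-3-oxonon-7-enoate (diastereomer mixture) | COC(=O)C(OC)C(=O)C(C)C(O)C/C=C(\C)I | intermediate
11 | methyl (7E)-8-iodo-2-methoxy-4-methyl-3,5-dioxonon-7-enoate | COC(=O)C(OC)C(=O)C(C)C(=O)C/C=C(\C)I | intermediate
12 | 4-hydroxy-6-[(2E)-3-iodobut-2-en-1-yl]-3-methoxy-5-methyl-2H-pyran-2-one | COc1c(O)c(C)c(C/C=C(\C)I)oc1=O | intermediate
13 | 6-[(2E)-3-iodobut-2-en-1-yl]-3,4-dimethoxy-5-methyl-2H-pyran-2-one | COc1c(C)c(C/C=C(\C)I)oc(=O)c1OC | intermediate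
14 | 7-phenylheptanoic acid | OC(=O)CCCCCCc1ccccc1 | starting material
15 | 1,3-dioxoisoindolin-2-yl 7-phenylheptanoate | O=C(CCCCCCc1ccccc1)ON1C(=O)c2ccccc2C1=O | intermediate
16 | 6-phenylhexyl radical | [CH2]CCCCCc1ccccc1 | intermediate
17 | lehualide E, 3,4-dimethoxy-5-methyl-6-[(2E)-3-methyl-9-phenylnon-2-en-1-yl]-2H-pyran-2-one | COc1c(C)c(C/C=C(\C)CCCCCCc2ccccc2)oc(=O)c1OC | target

**Step count**
Total: 9 steps. Longest linear sequence: 7 steps (steps 2, 3, 4, 5, 6, 7, 9, from pent-3-yn-1-ol).

**Three steps most likely to fail**

Step 9. What may go wrong: reductive homocoupling or protodeiodination of 13 at nickel outrunning capture of the radical, cathodic over-reduction of the pyranone, or nickel-hydride-mediated migration of the skipped alkene. The fallback replaces the radical cross-electrophile logic by a two-electron B-alkyl Suzuki–Miyaura coupling. It sets out from 13: commercial 6-phenylhex-1-ene is hydroborated with 9-BBN-H (THF, rt) to B-(6-phenylhexyl)-9-borabicyclo[3.3.1]nonane F1, which is coupled in the same flask with 13 [Pd(dppf)Cl2, AsPh3, Cs2CO3, DMF/THF/H2O, rt]. The stereoretentive coupling comes back to the route at 17.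

Step 4. What may go wrong: proton transfer from the doubly activated α-methylene of 8 to the strongly basic dienolate (enolisation instead of addition), followed by migration of the double bond into conjugation and self-condensation of the aldehyde. The fallback is a Lewis-acid-mediated, base-free vinylogous Mukaiyama aldol. It sets out from 4: TMSCl, Et3N, hexane, rt should give methyl 2-methoxy-3-(trimethylsilyloxy)pent-2-enoate F2; LDA, THF, −78 °C, then TMSCl should give 1,2-dimethoxy-1,3-bis(trimethylsilyloxy)penta-1,3-diene F3. F3 and 8 with BF3·OEt2 in CH2Cl2 at −78 °C, then dilute acid work-up, should deliver 10 through attack of the diene terminus on the activated aldehyde, and the route continues from 10.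

Step 2. What may go wrong: incomplete equilibration of the regioisomeric alkenylzirconium species, or delivery steered by the zirconium alkoxide, placing the metal and then iodine on C3, together with over-reduction by the excess hydride. The fallback takes the hydroxyl out of play with a temporary silyl ether. It sets out from 5: TBSCl, imidazole, DMF should give tert-butyldimethyl(pent-3-yn-1-yloxy)silane F4. Cp2Zr(H)Cl (3 equiv), THF, 50 °C should equilibrate to the C4-zirconated (E)-alkenylzirconocene chloride F5, which is iodinated in the flask (I2, 0 °C) to tert-butyl{[(3E)-4-iodopent-3-en-1-yl]oxy}dimethylsilane F6. TBAF, THF, 0 °C then returns to the route at 7.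

**Further compounds**
F1 | step 9 | B-(6-phenylhexyl)-9-borabicyclo[3.3.1]nonane | C(CCCCCc1ccccc1)B1C2CCCC1CCC2
F2 | step 4 | methyl 2-methoxy-3-(trimethylsilyloxy)pent-2-enoate | CCC(O[Si](C)(C)C)=C(OC)C(=O)OC
F3 | step 4 | 1,2-dimethoxy-1,3-bis(trimethylsilyloxy)penta-1,3-diene | CC=C(O[Si](C)(C)C)C(OC)=C(OC)O[Si](C)(C)C
F4 | step 2 | tert-butyldimethyl(pent-3-yn-1-yloxy)silane | CC#CCCO[Si](C)(C)C(C)(C)C
F5 | step 2 | (E)-alkenylzirconocene chloride derived from F4 (Cp rings drawn σ-bonded) | CC(C)(C)[Si](C)(C)OCC/C=C(\C)[Zr](Cl)(C1C=CC=C1)C1C=CC=C1
F6 | step 2 | tert-butyl{[(3E)-4-iodopent-3-en-1-yl]oxy}dimethylsilane | CC(C)(C)[Si](C)(C)OCC/C=C(\C)I
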